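**Assumption:** carbons are numbered C1 (ethyl CH3) to C15 (propenyl CH3), with C6' and C8' the hydroxymethyl carbons; the open-chain keto form drawn is taken as the target (it equilibrates with its C3 hemiketal in solution).

## Retrosynthetic overview

1. Myriaporone 4 comes from deprotection and C3 carbinol→ketone adjustment of a protected C1–C15 epoxy ketone. The only ring, the C10–C11 oxirane, is formed late, after fragment union, by C9-OH-directed epoxidation of a (Z)-trisubstituted alkene.
2. Key disconnection C8–C9: anti-selective boron aldol between a C1–C8 ketone (10 skeletal C) and a C9–C15 (2Z,5Z)-dienal (9 skeletal C), creating C8 and C9.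
3. C1–C8 ketone: C3 (temporary carbinol) from (R)-1,2-epoxybutane; C5 by catalytic asymmetric acetate aldol; C6 by Fráter–Seebach alkoxymethylation; C8/C8' by Weinreb amide → vinyl ketone → oxa-Michael.
4. C9–C15 dienal: C12 from (R)-Roche ester; C13=C14 by Z-selective Wittig; C10=C11 by Still–Gennari olefination.

## West fragment (C1–C8)

**Step 1**
Reactants: 1, (R)-1,2-epoxybutane
Product: 2, (R)-hex-5-en-3-ol
Conditions: CH2=CHMgBr, CuI (10 mol %), THF, −30 → 0 °C
Reagents that add atoms: vinylmagnesium bromide, C=C[Mg]Br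
Why: Cu-catalysed SN2 epoxide opening at the terminal CH2 leaves the carbinol centre (C3, a temporary stereocentre erased in step 23) untouched.

**Step 2**
Reactants: 2, (R)-hex-5-en-3-ol
Product: 3, (R)-triethyl(hex-5-en-3-yloxy)silane
Conditions: TESCl, imidazole, CH2Cl2, 0 °C → rt
Reagents that add atoms: chlorotriethylsilane, CC[Si](Cl)(CC)CC
Why: Standard silylation; TES is chosen so that C3-O can later be unmasked selectively in the presence of TBS ethers.

**Step 3**
Reactants: 3, (R)-triethyl(hex-5-en-3-yloxy)silane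
Product: 4, (R)-3-(triethylsilyloxy)pentanal (C1–C5)
Conditions: O3, CH2Cl2, −78 °C; then PPh3
Reagents that add atoms: ozone, O=[O+][O-]
Why: Ozonolysis with reductive work-up cleaves the terminal alkene to the aldehyde without touching the silyl ether.

**Step 4**
Reactants: 4, (R)-3-(triethylsilyloxy)pentanal
Product: 5, methyl (3S,5R)-3-hydroxy-5-(triethylsilyloxy)heptanoate
Conditions: CH2=C(OMe)OTMS, Carreira Ti(IV) catalyst (Ti(Oi-Pr)4 / NOBIN-derived tridentate Schiff-base ligand / 3,5-di-t-Bu-salicylic acid, 3 mol %; ligand antipode that gives Re-face addition), Et2O, 0 °C; then K2CO3, MeOH, 0 °C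
Reagents that add atoms: 1-methoxy-1-(trimethylsilyloxy)ethene, C=C(OC)O[Si](C)(C)C
Why: Catalyst-controlled asymmetric Mukaiyama acetate aldol sets the C5 carbinol (3S in the ester) by Re-face addition; the mild methanolysis removes only the TMS ether.

**Step 5**
Reactants: 5, methyl (3S,5R)-3-hydroxy-5-(triethylsilyloxy)heptanoate
Product: 6, methyl (2S,3S,5R)-3-hydroxy-2-[(4-methoxybenzyloxy)methyl]-5-(triethylsilyloxy)heptanoate
Conditions: LDA (2.2 equiv), THF, −78 → −20 °C; then PMBOCH2Cl, −78 → −30 °C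
Reagents that add atoms: 4-methoxybenzyl chloromethyl ether, COc1ccc(COCCl)cc1
Why: Fráter–Seebach alkylation: the chelated lithium alkoxide-enolate is alkylated anti to the C5 oxygen, setting C6 (2S) and delivering C6' already as its PMB ether.

**Step 6**
Reactants: 6, the β-hydroxy ester
Product: 7, (2S,3S,5R)-3-hydroxy-N-methoxy-2-[(4-methoxybenzyloxy)methyl]-N-methyl-5-(triethylsilyloxy)heptanamide
Conditions: MeNH(OMe)·HCl, i-PrMgCl, THF, −20 → 0 °C
Reagents that add atoms: N,O-dimethylhydroxylamine hydrochloride, CNOC.Cl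
Why: Weinreb amidation with the magnesium amide proceeds on α-branched β-hydroxy esters (as for the Roche ester) without epimerisation.

**Step 7**
Reactants: 7, the β-hydroxy Weinreb amide
Product: 8, (2S,3S,5R)-3-(tert-butyldimethylsilyloxy)-N-methoxy-2-[(4-methoxybenzyloxy)methyl]-N-methyl-5-(triethylsilyloxy)heptanamide
Conditions: TBSOTf, 2,6-lutidine, CH2Cl2, −78 → 0 °C
Reagents that add atoms: TBSOTf, CC(C)(C)[Si](C)(C)OS(=O)(=O)C(F)(F)F
Why: Silylation of the hindered C5 carbinol; TBS is a poor hydrogen-bond acceptor, which matters for facial control in step 19.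

**Step 8**
Reactants: 8, the TBS-protected Weinreb amide
Product: 9, (4S,5S,7R)-5-(tert-butyldimethylsilyloxy)-4-[(4-methoxybenzyloxy)methyl]-7-(triethylsilyloxy)non-1-en-3-one
Conditions: CH2=CHMgBr, THF, 0 °C; inverse quench into cold aq. NH4Cl
Reagents that add atoms: vinylmagnesium bromide, C=C[Mg]Br
Why: Weinreb ketone synthesis: the stable chelate stops at mono-addition and gives the vinyl ketone carrying C8 and C8'.

**Step 9**
Reactants: 9, the vinyl ketone
Product: 10, (4S,5S,7R)-5-(tert-butyldimethylsilyloxy)-1-(4-methoxybenzyloxy)-4-[(4-methoxybenzyloxy)methyl]-7-(triethylsilyloxy)nonan-3-one (West ketone)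
Conditions: 4-methoxybenzyl alcohol (5 equiv), PMe3 (10 mol %), THF, rt
Reagents that add atoms: 4-methoxybenzyl alcohol, COc1ccc(CO)cc1
Why: Phosphine-catalysed oxa-Michael addition to the unhindered vinyl ketone installs the C8' oxygen under near-neutral conditions that spare the C6 stereocentre.

## East fragment (C9–C15)

**Step 10**
Reactants: 11, methyl (R)-3-hydroxy-2-methylpropanoate ((R)-Roche ester)
Product: 12, methyl (R)-3-(tert-butyldimethylsilyloxy)-2-methylpropanoate
Conditions: TBSCl, imidazole, CH2Cl2, rt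
Reagents that add atoms: TBSCl, CC(C)(C)[Si](C)(C)Cl
Why: Standard silylation; the chiral-pool methyl stereocentre becomes C12.

**Step 11**
Reactants: 12, the TBS Roche ester
Product: 13, (S)-3-(tert-butyldimethylsilyloxy)-2-methylpropan-1-ol
Conditions: DIBAL-H (2.2 equiv), CH2Cl2, −78 → −40 °C
Reagents that add atoms: none
Why: Ester reduction to the alcohol (the descriptor changes only through CIP priorities), avoiding over-reduction problems of a direct ester→aldehyde step.

**Step 12**
Reactants: 13, the primary alcohol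
Product: 14, (R)-3-(tert-butyldimethylsilyloxy)-2-methylpropanal
Conditions: (COCl)2, DMSO, CH2Cl2, −78 °C; i-Pr2NEt; used crude
Reagents that add atoms: none
Why: Swern oxidation at low temperature with a hindered base gives the α-chiral aldehyde without racemisation.

**Step 13**
Reactants: 14, the Roche aldehyde
Product: 15, tert-butyldimethyl{[(2S,3Z)-2-methylpent-3-en-1-yl]oxy}silane
Conditions: EtPPh3Br, KHMDS, THF, −78 °C → rt
Reagents that add atoms: ethyltriphenylphosphonium bromide, CC[P+](c1ccccc1)(c1ccccc1)c1ccccc1.[Br-]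
Why: Salt-free Wittig reaction of a non-stabilised ylide gives the (Z)-C13=C14 alkene under kinetic control.

**Step 14**
Reactants: 15, the (Z)-alkenyl TBS ether
Product: 16, (2S,3Z)-2-methylpent-3-en-1-ol
Conditions: TBAF, THF, 0 °C → rt (volatile; kept in solution)
Reagents that add atoms: none
Why: Fluoride desilylation frees the primary alcohol that becomes C11.

**Step 15**
Reactants: 16, the alcohol
Product: 17, (2S,3Z)-2-methylpent-3-enal
Conditions: Dess–Martin periodinane, NaHCO3, CH2Cl2, 0 °C; used at once as a crude solution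
Reagents that add atoms: none
Why: Buffered Dess–Martin oxidation is non-basic, so the epimerisable β,γ-unsaturated aldehyde is obtained without racemisation or conjugation.

**Step 16**
Reactants: 17, the aldehyde
Product: 18, methyl (2Z,4S,5Z)-2,4-dimethylhepta-2,5-dienoate
Conditions: (CF3CH2O)2P(O)CH(CH3)CO2Me, KHMDS, 18-crown-6, THF, −78 °C
Reagents that add atoms: methyl 2-[bis(2,2,2-trifluoroethoxy)phosphoryl]propanoate, COC(=O)C(C)P(=O)(OCC(F)(F)F)OCC(F)(F)F
Why: Still–Gennari olefination gives the (Z)-trisubstituted C10=C11 enoate; the weakly basic phosphonate anion at −78 °C spares C12.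

**Step 17**
Reactants: 18, the (Z)-enoate
Product: 19, (2Z,4S,5Z)-2,4-dimethylhepta-2,5-dien-1-ol
Conditions: DIBAL-H, CH2Cl2, −78 °C
Reagents that add atoms: none
Why: 1,2-Reduction of the enoate to the allylic alcohol retains both alkene geometries.

**Step 18**
Reactants: 19, the dienol
Product: 20, (2Z,4S,5Z)-2,4-dimethylhepta-2,5-dienal (East aldehyde)
Conditions: Dess–Martin periodinane, NaHCO3, CH2Cl2, 0 °C; used immediately
Reagents that add atoms: none
Why: Mild buffered oxidation gives the (Z)-enal without Z→E isomerisation.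

## Fragment union and endgame

**Step 19**
Reactants: 10, West ketone; 20, East dienal
Product: 21, (3R,5S,6S,8R,9S,10Z,12S,13Z)-5-(tert-butyldimethylsilyloxy)-9-hydroxy-6,8-bis[(4-methoxybenzyloxy)methyl]-10,12-dimethyl-3-(triethylsilyloxy)pentadeca-10,13-dien-7-one
Conditions: 10, Cy2BCl, Et3N, Et2O, −78 → 0 °C; then 20 (1.5 equiv), −78 → −20 °C; pH 7 buffer/MeOH/H2O2, 0 °C
Reagents that add atoms: none
Why: Paterson boron aldol: Cy2BCl/Et3N gives the (E)-enol borinate at the less hindered C8 methylene, and the chair transition state gives the 8,9-anti product. The C6 centre (A1,3-minimised, formyl H-bond to the C6'-OPMB oxygen, bulky silylated C5 arm turned away) is expected to direct attack to the face giving (8R,9S).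

**Step 20**
Reactants: 21, the aldol adduct
Product: 22, (3R,5S,6S,8R,9S,10R,11S,12S,13Z)-10,11-epoxy derivative of 21 (threo epoxy alcohol)
Conditions: mCPBA (1.1 equiv), NaHCO3, CH2Cl2, −20 °C
Reagents that add atoms: mCPBA, OOC(=O)c1cccc(Cl)c1
Why: Henbest-type hydroxyl-directed epoxidation: A1,3 strain in the (Z)-trisubstituted allylic alcohol holds C9–H in the alkene plane, so the H-bonded peracid delivers oxygen syn to C9-OH and gives the (10R,11S) oxirane. The isolated cis-disubstituted C13=C14 alkene reacts much more slowly.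

**Step 21**
Reactants: 22, the epoxy alcohol
Product: 23, 9-O-TBS ether of 22 (all stereocentres as in 22)
Conditions: TBSOTf, 2,6-lutidine, CH2Cl2, −78 °C
Reagents that add atoms: TBSOTf, CC(C)(C)[Si](C)(C)OS(=O)(=O)C(F)(F)F
Why: Low-temperature silylation with a hindered base protects C9-OH before the C3 oxidation without opening the epoxide.

**Step 22**
Reactants: 23, the fully protected epoxide
Product: 24, 3-hydroxy compound (TES removed; 5,9-bis-OTBS and both PMB ethers retained)
Conditions: HF·pyridine, excess pyridine, THF, 0 °C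
Reagents that add atoms: none
Why: Buffered HF·pyridine cleaves the secondary TES ether much faster than the hindered secondary TBS ethers and leaves the epoxide intact.

**Step 23**
Reactants: 24, the C3 alcohol
Product: 25, the 3,7-dione (C3 ketone; 5,9-bis-OTBS, 6',8'-bis-OPMB, 10,11-epoxide)
Conditions: Dess–Martin periodinane, NaHCO3, CH2Cl2, rt
Reagents that add atoms: none
Why: C3-OH is the only free hydroxyl, and buffered Dess–Martin oxidation is compatible with the epoxide, alkene and ethers; the temporary C3 stereocentre is erased.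

**Step 24**
Reactants: 25, the dione
Product: 26, 6,8-bis(hydroxymethyl) compound (5,9-bis-OTBS retained)
Conditions: DDQ, CH2Cl2/pH 7 phosphate buffer (10:1), 0 °C
Reagents that add atoms: none
Why: Oxidative cleavage of both PMB ethers under buffered conditions; with C5 and C9 silylated, no neighbouring free OH can divert the reaction to PMP acetals.

**Step 25**
Reactants: 26, the bis-TBS ether
Product: 27, myriaporone 4
Conditions: HF·pyridine (excess), pyridine, THF, 0 °C → rt
Reagents that add atoms: none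
Why: Buffered fluoride desilylation removes the two secondary TBS ethers without base (no retro-aldol or β-elimination) and without strong acid (epoxide retained); the product equilibrates with its hemiketal form.

## Compound list

1 | (R)-1,2-epoxybutane | CC[C@@H]1CO1 | starting material
2 | (R)-hex-5-en-3-ol | CC[C@@H](O)CC=C | intermediate
3 | (R)-triethyl(hex-5-en-3-yloxy)silane | CC[C@@H](O[Si](CC)(CC)CC)CC=C | intermediate
4 | (R)-3-(triethylsilyloxy)pentanal | CC[C@@H](O[Si](CC)(CC)CC)CC=O | intermediate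
5 | methyl (3S,5R)-3-hydroxy-5-(triethylsilyloxy)heptanoate | CC[C@@H](O[Si](CC)(CC)CC)C[C@H](O)CC(=O)OC | intermediate
6 | methyl (2S,3S,5R)-3-hydroxy-2-[(4-methoxybenzyloxy)methyl]-5-(triethylsilyloxy)heptanoate | CC[C@@H](O[Si](CC)(CC)CC)C[C@H](O)[C@H](COCc1ccc(OC)cc1)C(=O)OC | intermediate
7 | (2S,3S,5R)-3-hydroxy-N-methoxy-2-[(4-methoxybenzyloxy)methyl]-N-methyl-5-(triethylsilyloxy)heptanamide | CC[C@@H](O[Si](CC)(CC)CC)C[C@H](O)[C@H](COCc1ccc(OC)cc1)C(=O)N(C)OC | intermediate
8 | 3-O-TBS ether of 7 | CC[C@@H](O[Si](CC)(CC)CC)C[C@H](O[Si](C)(C)C(C)(C)C)[C@H](COCc1ccc(OC)cc1)C(=O)N(C)OC | intermediate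
9 | (4S,5S,7R)-5-(TBS-oxy)-4-[(PMB-oxy)methyl]-7-(TES-oxy)non-1-en-3-one | CC[C@@H](O[Si](CC)(CC)CC)C[C@H](O[Si](C)(C)C(C)(C)C)[C@H](COCc1ccc(OC)cc1)C(=O)C=C | intermediate
10 | (4S,5S,7R)-5-(TBS-oxy)-1-(PMB-oxy)-4-[(PMB-oxy)methyl]-7-(TES-oxy)nonan-3-one (West ketone) | CC[C@@H](O[Si](CC)(CC)CC)C[C@H](O[Si](C)(C)C(C)(C)C)[C@H](COCc1ccc(OC)cc1)C(=O)CCOCc1ccc(OC)cc1 | intermediate
11 | methyl (R)-3-hydroxy-2-methylpropanoate ((R)-Roche ester) | COC(=O)[C@H](C)CO | starting material
12 | methyl (R)-3-(TBS-oxy)-2-methylpropanoate | COC(=O)[C@H](C)CO[Si](C)(C)C(C)(C)C | intermediate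
13 | (S)-3-(TBS-oxy)-2-methylpropan-1-ol | OC[C@H](C)CO[Si](C)(C)C(C)(C)C | intermediate
14 | (R)-3-(TBS-oxy)-2-methylpropanal | O=C[C@H](C)CO[Si](C)(C)C(C)(C)C | intermediate
15 | tert-butyldimethyl{[(2S,3Z)-2-methylpent-3-en-1-yl]oxy}silane | C/C=C\[C@H](C)CO[Si](C)(C)C(C)(C)C | intermediate
16 | (2S,3Z)-2-methylpent-3-en-1-ol | C/C=C\[C@H](C)CO | intermediate
17 | (2S,3Z)-2-methylpent-3-enal | C/C=C\[C@H](C)C=O | intermediate
18 | methyl (2Z,4S,5Z)-2,4-dimethylhepta-2,5-dienoate | C/C=C\[C@H](C)/C=C(/C)C(=O)OC | intermediate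
19 | (2Z,4S,5Z)-2,4-dimethylhepta-2,5-dien-1-ol | C/C=C\[C@H](C)/C=C(/C)CO | intermediate
20 | (2Z,4S,5Z)-2,4-dimethylhepta-2,5-dienal (East aldehyde) | C/C=C\[C@H](C)/C=C(/C)C=O | intermediate
21 | (3R,5S,6S,8R,9S,10Z,12S,13Z)-5-(TBS-oxy)-9-hydroxy-6,8-bis[(PMB-oxy)methyl]-10,12-dimethyl-3-(TES-oxy)pentadeca-10,13-dien-7-one | C/C=C\[C@H](C)/C=C(/C)[C@@H](O)[C@@H](COCc1ccc(OC)cc1)C(=O)[C@@H](COCc1ccc(OC)cc1)[C@@H](O[Si](C)(C)C(C)(C)C)C[C@H](O[Si](CC)(CC)CC)CC | intermediate
22 | (10R,11S)-10,11-epoxide of 21 (9-OH free) | C/C=C\[C@H](C)[C@@H]1O[C@]1(C)[C@@H](O)[C@@H](COCc1ccc(OC)cc1)C(=O)[C@@H](COCc1ccc(OC)cc1)[C@@H](O[Si](C)(C)C(C)(C)C)C[C@H](O[Si](CC)(CC)CC)CC | intermediate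
23 | 9-O-TBS ether of 22 | C/C=C\[C@H](C)[C@@H]1O[C@]1(C)[C@@H](O[Si](C)(C)C(C)(C)C)[C@@H](COCc1ccc(OC)cc1)C(=O)[C@@H](COCc1ccc(OC)cc1)[C@@H](O[Si](C)(C)C(C)(C)C)C[C@H](O[Si](CC)(CC)CC)CC | intermediate
24 | 3-hydroxy compound (23 minus TES) | C/C=C\[C@H](C)[C@@H]1O[C@]1(C)[C@@H](O[Si](C)(C)C(C)(C)C)[C@@H](COCc1ccc(OC)cc1)C(=O)[C@@H](COCc1ccc(OC)cc1)[C@@H](O[Si](C)(C)C(C)(C)C)C[C@H](O)CC | intermediate
25 | 3,7-dione (5,9-bis-OTBS, 6',8'-bis-OPMB, 10,11-epoxide) | C/C=C\[C@H](C)[C@@H]1O[C@]1(C)[C@@H](O[Si](C)(C)C(C)(C)C)[C@@H](COCc1ccc(OC)cc1)C(=O)[C@@H](COCc1ccc(OC)cc1)[C@@H](O[Si](C)(C)C(C)(C)C)CC(=O)CC | intermediate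
26 | 5,9-bis-O-TBS myriaporone 4 | C/C=C\[C@H](C)[C@@H]1O[C@]1(C)[C@@H](O[Si](C)(C)C(C)(C)C)[C@@H](CO)C(=O)[C@@H](CO)[C@@H](O[Si](C)(C)C(C)(C)C)CC(=O)CC | intermediate
27 | myriaporone 4, (5S,6S,8R,9S)-5,9-dihydroxy-6,8-bis(hydroxymethyl)-9-{(2R,3S)-2-methyl-3-[(2S,3Z)-pent-3-en-2-yl]oxiran-2-yl}nonane-3,7-dione | C/C=C\[C@H](C)[C@@H]1O[C@]1(C)[C@@H](O)[C@@H](CO)C(=O)[C@@H](CO)[C@@H](O)CC(=O)CC | target

## Summary

**Total steps:** 25 (West 9, East 9, union and endgame 7).

**Longest linear sequence:** 16 steps (steps 1–9 then 19–25; the sequence from 11 through steps 10–18 then 19–25 is equally long).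

**Steps most likely to fail, with fallbacks**

1. **Step 19 (fragment-coupling aldol).** Risks are β-alkoxide loss from the C8 enolate, Z→E isomerisation of 20, and insufficient facial control by C6. Fallback: move the union to the C5–C6 bond. Build C8/C9 first on the East side by an auxiliary-controlled anti-aldol of a 3-(PMB-oxy)propionate equivalent with 20, elaborate to the C6'–C15 ketone, and add aldehyde 4 last in a substrate-controlled anti-aldol.
2. **Step 5 (Fráter–Seebach alkylation with PMBOCH2Cl).** Risks are O-alkylation and the lability of the chloromethyl ether. Fallback: set C5 and C6 together by Ir-catalysed anti-selective (hydroxymethyl)allylation of aldehyde 4 with vinyl ethylene carbonate (Krische), then convert the vinyl group into the C7 ketone after differentiating the diol.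
3. **Step 9 (phosphine-catalysed oxa-Michael on 9).** Risks are epimerisation or β-elimination at C5/C6 and incomplete addition. Fallback: abandon the enone. Reduce amide 8 to the C7 aldehyde, add allylmagnesium bromide, cleave the alkene by ozonolysis/NaBH4 to the 1,3-diol, PMB-protect the primary alcohol and oxidise the C7 carbinol, so that C8/C8' arrive by carbonyl addition instead of conjugate addition.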